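**Retrosynthetic overview**

1. The last step only unmasks the phenol (aryl silyl ether). The protected target is made in one operation from an open-chain masked triketide and prenal.
2. Key disconnections: C4–C4a and O1–C2 of the pyran ring B (prenal supplies C2–C3–C4) together with C5–C6 of the benzene ring A. Ring B forms first (Knoevenagel, then oxa-6π), ring A second (aldol-type closure and dehydration), in the same flask.
3. Enabling feature: in the chain ArCH2CH2–C5(=O)–C4aH2–C8a(=O)–C8H=C7(O-prenyl)–C6H3 the C4a methylene is the only carbon between two carbonyls, the C8a carbonyl oxygen is the future O1, and the C6 methyl of the enol ether is a vinylogous donor six atoms from the C5 ketone. The C7 oxygen already carries the prenyl group, so the 5-alkyl-7-alkoxy pattern of ring A is fixed by the chain.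
4. The chain comes from C-acylation of the kinetic enolate of (E)-4-(prenyloxy)pent-3-en-2-one with 3-(4-silyloxyphenyl)propanoyl chloride; the enol ether comes from pent-3-yn-2-one and prenol.

Key step: step 4

Remark: chromene numbering (O1, C2, C3, C4, C4a, C5 to C8, C8a) is used for the atoms of all precursors. The target has no stereocentre; only the E enol ether geometry of the intermediates is defined.

**Route**

Step 1
Reactants: 1 3-(4-hydroxyphenyl)propanoic acid
Product: 3 3-{4-[tri(propan-2-yl)silyloxy]phenyl}propanoic acid, via bis-silyl ester 2 (not isolated)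
Conditions: TIPSCl (2.3 equiv), imidazole (5 equiv), DMF, rt; then AcOH/THF/H2O (3:1:1), rt
Reagents that add atoms: chlorotri(propan-2-yl)silane (TIPSCl), CC(C)[Si](Cl)(C(C)C)C(C)C
Why: Imidazole-promoted silylation caps both the phenol and the acid, and the silyl ester, far more labile than the aryl TIPS ether, is then hydrolysed selectively by aqueous acetic acid (standard silyl protection followed by selective silyl ester cleavage).

Step 2
Reactants: 4 pent-3-yn-2-one; 5 3-methylbut-2-en-1-ol (prenol)
Product: 6 (3E)-4-[(3-methylbut-2-en-1-yl)oxy]pent-3-en-2-one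
Conditions: PMe3 (10 mol %), CH2Cl2, 0 °C to rt
Reagents that add atoms: none
Why: Phosphine-catalysed oxa-Michael addition of the alcohol to the conjugated ynone places the prenyloxy group on the beta carbon and should deliver the thermodynamically favoured E enol ether under neutral conditions that leave the prenyl group untouched.

Step 3
Reactants: 3 3-{4-[tri(propan-2-yl)silyloxy]phenyl}propanoic acid; 6 (3E)-4-[(3-methylbut-2-en-1-yl)oxy]pent-3-en-2-one
Product: 9 (6E)-7-[(3-methylbut-2-en-1-yl)oxy]-1-{4-[tri(propan-2-yl)silyloxy]phenyl}oct-6-ene-3,5-dione, via acid chloride 7 (not isolated), via lithium enolate 8 (not isolated)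
Conditions: 3, (COCl)2, DMF (cat.), CH2Cl2, 0 °C to rt, then evaporation; 6 (2.0 equiv), LiN(SiMe3)2 (2.1 equiv), THF, −78 °C; then 7, −78 °C; aq NH4Cl; Et3N-deactivated silica
Reagents that add atoms: none
Why: Kinetic deprotonation of the beta-alkoxy enone occurs at the alpha' methyl group and Claisen-type C-acylation of this lithium enolate by the acid chloride gives the 1,3-diketone, the second equivalent of enolate absorbing the acidic proton of the product (the standard acylation used for 4-pyranone precursors), while acid is avoided in the work-up because it would cyclize 9 to a 4-pyranone.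

Step 4
Reactants: 9 (6E)-7-[(3-methylbut-2-en-1-yl)oxy]-1-{4-[tri(propan-2-yl)silyloxy]phenyl}oct-6-ene-3,5-dione; 10 3-methylbut-2-enal (prenal)
Product: 14 {4-[2-{2,2-dimethyl-7-[(3-methylbut-2-en-1-yl)oxy]-2H-chromen-5-yl}ethyl]phenoxy}tri(propan-2-yl)silane, via Knoevenagel dienone 11 (not isolated), via 2H-pyran 12 (not isolated), via ring A carbinol 13 (not isolated)
Conditions: 10 (1.1 equiv), piperidine (10 mol %), AcOH (10 mol %), 4 Å MS, THF, rt; then KOtBu (3 equiv), 0 °C to rt; AcOH, rt
Reagents that add atoms: none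
Why: Proposed new method: piperidinium-catalysed Knoevenagel condensation of prenal at the C4a methylene of 9 gives dienone 11 (C4–C4a bond), the C8a carbonyl oxygen then closes ring B by a thermal disrotatory oxa-6π electrocyclization onto the CMe2 terminus (O1–C2 bond) to give 2H-pyran 12, and KOtBu finally deprotonates the C6 methyl so that the extended enolate closes ring A by a 6-(enolendo)-exo-trig aldol-type addition of C6 to the C5 ketone (equally describable as a 6π closure of the trienolate) to give carbinol 13, which aromatizes by loss of water. The closest known reaction types are the formal oxa-(3+3) annulation of 1,3-diketones with enals and the biomimetic aldol aromatization of masked poly-beta-carbonyl chains to resorcinols; their union in one flask, with an enol-ether methyl as the vinylogous donor, is what is new. The condensation must come first, because it removes both C4a hydrogens and so prevents the C5 carbonyl from being switched off as a diketonate under base. The only stereocentre that appears, C5 of 13, is racemic and is erased by the dehydration, so nothing has to be controlled. The selectivity needed is regiochemical and is written into the chain: prenal can only condense at the one doubly activated carbon, O1 can only be the C8a oxygen because the C5 oxygen leaves as water, and C6 can only reach C5, so the 5-alkyl-7-alkoxy pattern does not depend on the directing effects of a phenol. Closure of the C5 enolate onto C7 with loss of prenoxide should be slower (fully substituted vinylogous ester carbon), and in pyran 12 the former C4 Michael acceptor is masked.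

Step 5
Reactants: 14 {4-[2-{2,2-dimethyl-7-[(3-methylbut-2-en-1-yl)oxy]-2H-chromen-5-yl}ethyl]phenoxy}tri(propan-2-yl)silane
Product: 15 4-{2-[2,2-dimethyl-7-(3-methylbut-2-en-1-yloxy)-2H-chromen-5-yl]ethyl}phenol
Conditions: Bu4NF (1.1 equiv), THF, 0 °C; aq NH4Cl
Reagents that add atoms: none
Why: Fluoride-induced cleavage of the aryl silyl ether (desilylation) frees the phenol while the prenyl ether and the chromene are inert to Bu4NF.

**Compound list**

1 | 3-(4-hydroxyphenyl)propanoic acid | O=C(O)CCc1ccc(O)cc1 | starting material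
2 | tri(propan-2-yl)silyl 3-{4-[tri(propan-2-yl)silyloxy]phenyl}propanoate | CC(C)[Si](OC(=O)CCc1ccc(O[Si](C(C)C)(C(C)C)C(C)C)cc1)(C(C)C)C(C)C | intermediate
3 | 3-{4-[tri(propan-2-yl)silyloxy]phenyl}propanoic acid | O=C(O)CCc1ccc(O[Si](C(C)C)(C(C)C)C(C)C)cc1 | intermediate
4 | pent-3-yn-2-one | CC#CC(C)=O | starting material
5 | 3-methylbut-2-en-1-ol (prenol) | CC(C)=CCO | starting material
6 | (3E)-4-[(3-methylbut-2-en-1-yl)oxy]pent-3-en-2-one | CC(C)=CCO/C(C)=C/C(C)=O | intermediate
7 | 3-{4-[tri(propan-2-yl)silyloxy]phenyl}propanoyl chloride | O=C(Cl)CCc1ccc(O[Si](C(C)C)(C(C)C)C(C)C)cc1 | intermediate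
8 | lithium (3E)-4-[(3-methylbut-2-en-1-yl)oxy]penta-1,3-dien-2-olate | [Li+].C=C([O-])/C=C(C)/OCC=C(C)C | intermediate
9 | (6E)-7-[(3-methylbut-2-en-1-yl)oxy]-1-{4-[tri(propan-2-yl)silyloxy]phenyl}oct-6-ene-3,5-dione | CC(C)=CCO/C(C)=C/C(=O)CC(=O)CCc1ccc(O[Si](C(C)C)(C(C)C)C(C)C)cc1 | intermediate
10 | 3-methylbut-2-enal (prenal) | CC(C)=CC=O | starting material
11 | (6E)-4-(3-methylbut-2-en-1-ylidene)-7-[(3-methylbut-2-en-1-yl)oxy]-1-{4-[tri(propan-2-yl)silyloxy]phenyl}oct-6-ene-3,5-dione (alkylidene geometry not fixed) | CC(C)=CC=C(C(=O)CCc1ccc(O[Si](C(C)C)(C(C)C)C(C)C)cc1)C(=O)/C=C(C)/OCC=C(C)C | intermediate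
12 | 1-{2,2-dimethyl-6-[(1E)-2-[(3-methylbut-2-en-1-yl)oxy]prop-1-en-1-yl]-2H-pyran-5-yl}-3-{4-[tri(propan-2-yl)silyloxy]phenyl}propan-1-one | CC(C)=CCO/C(C)=C/C1=C(C(=O)CCc2ccc(O[Si](C(C)C)(C(C)C)C(C)C)cc2)C=CC(C)(C)O1 | intermediate
13 | 2,2-dimethyl-7-[(3-methylbut-2-en-1-yl)oxy]-5-(2-{4-[tri(propan-2-yl)silyloxy]phenyl}ethyl)-5,6-dihydro-2H-chromen-5-ol (racemic) | CC(C)=CCOC1=CC2=C(C=CC(C)(C)O2)C(O)(CCc2ccc(O[Si](C(C)C)(C(C)C)C(C)C)cc2)C1 | intermediate
14 | {4-[2-{2,2-dimethyl-7-[(3-methylbut-2-en-1-yl)oxy]-2H-chromen-5-yl}ethyl]phenoxy}tri(propan-2-yl)silane | CC(C)=CCOc1cc(CCc2ccc(O[Si](C(C)C)(C(C)C)C(C)C)cc2)c2c(c1)OC(C)(C)C=C2 | intermediate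
15 | 4-{2-[2,2-dimethyl-7-(3-methylbut-2-en-1-yloxy)-2H-chromen-5-yl]ethyl}phenol | CC(C)=CCOc1cc(CCc2ccc(O)cc2)c2c(c1)OC(C)(C)C=C2 | target

**Step count**

Total steps: 5. Longest linear sequence: 4 steps (step 1 or step 2, then steps 3, 4 and 5).

**Steps most likely to fail**

Step 4. What may go wrong:
- Diversion of the dienone and pyran manifold: closure of the C6 extended enolate onto C4 of dienone 11 (Michael-type), or closure of the C5 enolate onto C7 with loss of the prenyloxy group.
- Consumption of the amine catalyst by addition–elimination at C7.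
- Stalling at the 2H-pyran stage.
- Partial loss of the silyl group under KOtBu; this would be harmless, since step 5 removes it anyway.

Fallback with known chemistry, setting out from 10 and coming back to the route at 15: ring A is taken as a ready-made arene and ring B is annulated onto a phenol. 5-Bromobenzene-1,3-diol F1 is mono-alkylated with prenyl bromide (K2CO3, acetone) to 3-bromo-5-[(3-methylbut-2-en-1-yl)oxy]phenol F2. Hydroboration of commercial tert-butyldimethyl(4-vinylphenoxy)silane F3 with 9-BBN gives 9-{2-[4-(tert-butyldimethylsilyloxy)phenyl]ethyl}-9-borabicyclo[3.3.1]nonane F4, which is coupled in the same flask with F2 (Pd(dppf)Cl2, K3PO4, THF/H2O, 60 °C; B-alkyl Suzuki–Miyaura coupling) to 3-{2-[4-(tert-butyldimethylsilyloxy)phenyl]ethyl}-5-[(3-methylbut-2-en-1-yl)oxy]phenol F5. Ortho-selective chromenylation of F5 with prenal 10 (PhB(OH)2, AcOH, toluene, reflux) should give the tert-butyldimethylsilyl analogue of 14, tert-butyl{4-[2-{2,2-dimethyl-7-[(3-methylbut-2-en-1-yl)oxy]-2H-chromen-5-yl}ethyl]phenoxy}dimethylsilane F6. Reaction is expected at the ring carbon ortho to the hydroxyl and para to the prenyloxy group, by analogy with 3-alkoxyphenols, though the position between the two oxygens may compete. Bu4NF then gives 15.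

Step 3. What may go wrong:
- O-acylation or double acylation of the enolate.
- Quenching of the enolate by proton transfer from the product.
- Acid-triggered cyclization of the product to a 4-pyranone during work-up or chromatography.

Fallback, setting out from 3 (with 6 as the partner) and coming back at 9: an aldol addition and oxidation replace the acylation. Acid 3 is reduced with BH3·SMe2 to 3-{4-[tri(propan-2-yl)silyloxy]phenyl}propan-1-ol F7, which is oxidized with Dess–Martin periodinane to 3-{4-[tri(propan-2-yl)silyloxy]phenyl}propanal F8. Aldol addition of lithium enolate 8 (from 6 and LiN(SiMe3)2, THF, −78 °C) to F8 gives racemic (6E)-3-hydroxy-7-[(3-methylbut-2-en-1-yl)oxy]-1-{4-[tri(propan-2-yl)silyloxy]phenyl}oct-6-en-5-one F9. Buffered Dess–Martin oxidation of the beta-hydroxy ketone then gives 9.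

Step 2. What may go wrong:
- Phosphine-triggered isomerization of the ynone to the allenone.
- Gamma-addition or oligomerization instead of clean beta-addition.
- Formation of an E/Z mixture.

Fallback, setting out from 5 and coming back at 6: acid-catalysed trans-etherification (vinylogous transesterification) of commercial (3E)-4-methoxypent-3-en-2-one F10 with prenol 5 (pyridinium p-toluenesulfonate cat., toluene, 80 °C, with removal of the volatile alcohol) gives 6.

**Further compounds**

F1 | step 4 | 5-bromobenzene-1,3-diol | Oc1cc(O)cc(Br)c1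
F2 | step 4 | 3-bromo-5-[(3-methylbut-2-en-1-yl)oxy]phenol | CC(C)=CCOc1cc(O)cc(Br)c1
F3 | step 4 | tert-butyldimethyl(4-vinylphenoxy)silane | C=Cc1ccc(O[Si](C)(C)C(C)(C)C)cc1
F4 | step 4 | 9-{2-[4-(tert-butyldimethylsilyloxy)phenyl]ethyl}-9-borabicyclo[3.3.1]nonane | CC(C)(C)[Si](C)(C)Oc1ccc(CCB2C3CCCC2CCC3)cc1
F5 | step 4 | 3-{2-[4-(tert-butyldimethylsilyloxy)phenyl]ethyl}-5-[(3-methylbut-2-en-1-yl)oxy]phenol | CC(C)=CCOc1cc(O)cc(CCc2ccc(O[Si](C)(C)C(C)(C)C)cc2)c1
F6 | step 4 | tert-butyl{4-[2-{2,2-dimethyl-7-[(3-methylbut-2-en-1-yl)oxy]-2H-chromen-5-yl}ethyl]phenoxy}dimethylsilane | CC(C)=CCOc1cc(CCc2ccc(O[Si](C)(C)C(C)(C)C)cc2)c2c(c1)OC(C)(C)C=C2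
F7 | step 3 | 3-{4-[tri(propan-2-yl)silyloxy]phenyl}propan-1-ol | OCCCc1ccc(O[Si](C(C)C)(C(C)C)C(C)C)cc1
F8 | step 3 | 3-{4-[tri(propan-2-yl)silyloxy]phenyl}propanal | O=CCCc1ccc(O[Si](C(C)C)(C(C)C)C(C)C)cc1
F9 | step 3 | (6E)-3-hydroxy-7-[(3-methylbut-2-en-1-yl)oxy]-1-{4-[tri(propan-2-yl)silyloxy]phenyl}oct-6-en-5-one (racemic) | CC(C)=CCO/C(C)=C/C(=O)CC(O)CCc1ccc(O[Si](C(C)C)(C(C)C)C(C)C)cc1
F10 | step 2 | (3E)-4-methoxypent-3-en-2-one | CO/C(C)=C/C(C)=O
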